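The readings are calculated with made-up constants; the scatter is artificial.

The constants of this chemistry are hidden at this stage, so the two earlier runs must stand in for them.

| flask | starting material | remark | time |
|---|---|---|---|
| autumn | 0.070 M | run made earlier |  |
| spring | 0.11 M | run made earlier |  |
| flask | 0.050 M |  | 3.0 h |

- autumn (time / h: isomer of the product / %, target / %): 0.417: 6.4, 30.1; 0.667: 9.8, 43.0; 1.00: 12.7, 53.0; 1.50: 12.3, 62.0; 2.50: 13.9, 65.3
- spring (time / h: isomer of the product / %, target / %): 0.417: 8.3, 30.1; 0.667: 12.1, 44.0; 1.00: 13.6, 53.5; 1.50: 12.7, 59.1; 2.50: 13.3, 65.2

(standard deviation of a reading: 1 percentage point)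

- a reading or a percentage of target counts all its forms, free or not

1. the best time, 3.0 h at the latest, for isomer of the product
2. the amount of isomer of the product, in percent of the starting material charged, at that time
3. the first time at which isomer of the product reaches 4.0 %, in the same percent

The end state comes first. Isomer of the product averages 13.1 % over the last two autumn readings and 13.0 % over the last two spring readings. The mean of these, 13.1 %, is the isomer ceiling: the height at which the readings of isomer of the product level off in these two runs, in percent of the charge. The opposite outcome, a ceiling that moves with concentration, would need the two means to part by about twice the 1 percentage point that their difference carries. They stand 0.1 points apart, so this reckoning keeps the ceiling for the flask at 0.050 M.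

The approach comes next. The earliest isomer readings of the two runs average 7.35 %, and an exponential climb to the ceiling through them has rate 1.99 h⁻¹, which puts 4.0 % at 0.184 h in this reckoning. From 1.00 h on, the isomer readings of both runs lie within 1 point of the ceiling, so they name no single best time. The forecast gives 13.4 % at 2.5 h, and 4.0 % at 0.23 h, later than this reckoning, while granting that the “best time is therefore poorly defined”.

The flask peaks at 13.2 % at 1.60 h, on the ceiling, and reaches 4.0 % at 0.167 h.

    starting material ⇌ target (K = 2.50, k = 3.03 × 10⁻⁴ s⁻¹)
    starting material ⇌ isomer of the product (K = 1.40, k = 7.75 × 10⁻⁵ s⁻¹)
    crystals ⇌ target, rate k3*(cs3 - [target]) while solid is left; crystals form when [target] > cs3 (solubility = 0.540 mM, k = 0.00283 s⁻¹)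
    starting material ⇌ dormant form (K = 8.67, k = 8.10 × 10⁻⁵ s⁻¹)

At 1.60 h the flask holds 13.2 % of isomer of the product against 9.44 % of starting material, a ratio of 1.40, which matches the equilibrium constant 1.4 of that step, so its forward and backward rates are equal there, a momentary quasi-equilibrium. At 3.00 h the flask's ratio stands at 3.99, above that constant, and isomer of the product is down to 11.7 %. The neighbour flask at 0.020 M peaks at 13.3 %, again on the ceiling.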